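**Plan**
- Lettering: ring A is the terminal 3,5-dihydroxyphenoxy ring and rings B–E follow along the chain. In B–E, C-1 is the carbon whose oxygen leads back towards ring A. The target is achiral with no stereocentre, and no ring is built because all five benzene rings are bought.
- Enabling feature: the hydroxyls at B C-4 and D C-4 lie para to the ether carbons B C-1 and D C-1. Those at C C-2, C C-6, E C-2 and E C-6 lie ortho to C C-1 and E C-1. A formyl group at each of these six sites first activates that ether carbon for fluoride displacement and is then exchanged for OH.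
- Retrosynthetic cuts: first the five O–CH3 bonds. Next the six aryl C–OH bonds just named, back to C–CHO in one Baeyer–Villiger operation. Last the ether bonds to C C-1, E C-1, D C-1 and B C-1.
- Forward: A+B and C+D are joined first by the two slow, para-formyl-activated displacements at 120 °C, with ring C carrying its formyl groups as dioxolanes. D–O–E and finally B–O–C are then made by the two fast, doubly ortho-activated displacements at or below room temperature.
- In this order no 2,6-diformylaryl ether meets a hot phenoxide, and every conceivable aryloxy exchange but one is degenerate.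

Key step: step 13

Assumption: 4-fluoro-3,5-dimethoxybenzaldehyde, 2-fluoro-5-methoxybenzaldehyde and 3,5-dimethoxyphenol are taken as purchasable building blocks; all free polyphenols are handled under argon.

**Step 1**
Reactants: 1 4-fluoro-3,5-dimethoxybenzaldehyde
Product: 2 4-fluoro-3-hydroxy-5-methoxybenzaldehyde
Conditions: BBr3 (1.0 equiv), CH2Cl2, −78 → 0 °C; H2O
Reagents that add atoms: none
Why: Lewis-acid cleavage of an aryl methyl ether: the two methoxy groups are equivalent, so only one monophenol can form, and one equivalent of BBr3 at low temperature should stop mainly there because the aryloxyborane formed is a poorer Lewis base than 1, while unchanged 1 and any diol are easy to separate.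

**Step 2**
Reactants: 2 4-fluoro-3-hydroxy-5-methoxybenzaldehyde
Product: 3 3-(allyloxy)-4-fluoro-5-methoxybenzaldehyde (the common B/D unit)
Conditions: allyl bromide, K2CO3, acetone, reflux
Reagents that add atoms: allyl bromide, C=CCBr
Why: Williamson ether synthesis; at 56 °C the C–F bond, deactivated in the phenoxide and only singly activated in 3, should not be displaced.

**Step 3**
Reactants: 4 2-fluoro-5-methoxybenzaldehyde
Product: 5 2-(2-fluoro-5-methoxyphenyl)-1,3-dioxolane
Conditions: ethylene glycol, TsOH·H2O (cat.), toluene, reflux, Dean–Stark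
Reagents that add atoms: ethylene glycol, OCCO
Why: Acid-catalysed acetalisation with azeotropic removal of water masks the aldehyde against butyllithium.

**Step 4**
Reactants: 5 2-(2-fluoro-5-methoxyphenyl)-1,3-dioxolane
Product: 8 2-fluoro-5-methoxybenzene-1,3-dicarbaldehyde (the E unit), via aryllithium 6 (not isolated), via acetal aldehyde 7 (not isolated)
Conditions: n-BuLi, PMDTA, THF, −78 °C; DMF, −78 → 0 °C; 2 M aq HCl, rt
Reagents that add atoms: N,N-dimethylformamide, CN(C)C=O; water, O
Why: Directed ortho-metalation and formylation: with PMDTA saturating lithium the deprotonation follows C–H acidity and should occur next to fluorine rather than next to methoxy, −78 °C suppresses aryne formation, and the acidic work-up collapses the hemiaminal and hydrolyses the dioxolane.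

**Step 5**
Reactants: 8 2-fluoro-5-methoxybenzene-1,3-dicarbaldehyde
Product: 9 2-fluoro-5-hydroxybenzene-1,3-dicarbaldehyde
Conditions: BBr3 (2.5 equiv), CH2Cl2, −78 → 0 °C; H2O
Reagents that add atoms: none
Why: BBr3 demethylation of an aryl methyl ether, routinely applied to fluoro(methoxy)benzaldehydes; kept at or below 0 °C, the aryl fluoride and (after hydrolytic work-up) both formyl groups should be retained.

**Step 6**
Reactants: 9 2-fluoro-5-hydroxybenzene-1,3-dicarbaldehyde
Product: 10 4-fluoro-3,5-bis(1,3-dioxolan-2-yl)phenol (the masked C unit)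
Conditions: ethylene glycol (excess), TsOH·H2O (cat.), toluene, reflux, Dean–Stark
Reagents that add atoms: ethylene glycol, OCCO
Why: Double acid-catalysed acetalisation takes away both acceptor groups, so the C–F bond of 10 is inert while its phenoxide serves as a nucleophile.

**Step 7**
Reactants: 11 3,5-dimethoxyphenol; 3 3-(allyloxy)-4-fluoro-5-methoxybenzaldehyde
Product: 12 3-(allyloxy)-4-(3,5-dimethoxyphenoxy)-5-methoxybenzaldehyde (A–B allyl ether)
Conditions: K2CO3, DMSO, 120 °C
Reagents that add atoms: none
Why: Nucleophilic aromatic substitution (addition–elimination) at the C–F carbon para to formyl, the standard diaryl ether synthesis from 4-fluorobenzaldehydes; renewed attack of the same phenoxide on B C-1 of 12 is degenerate, and the allyl ether stays well below its Claisen rearrangement temperature.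

**Step 8**
Reactants: 12 A–B allyl ether
Product: 13 4-(3,5-dimethoxyphenoxy)-3-hydroxy-5-methoxybenzaldehyde (A–B phenol)
Conditions: Pd(PPh3)4 (5 mol %), morpholine, THF, rt
Reagents that add atoms: none
Why: Tsuji–Trost-type deallylation: zerovalent palladium ionises the aryl allyl ether and morpholine traps the allyl fragment, conditions that leave aldehyde, methyl ethers and the diaryl ether alone.

**Step 9**
Reactants: 10 4-fluoro-3,5-bis(1,3-dioxolan-2-yl)phenol; 3 3-(allyloxy)-4-fluoro-5-methoxybenzaldehyde
Product: 14 3-(allyloxy)-4-[4-fluoro-3,5-bis(1,3-dioxolan-2-yl)phenoxy]-5-methoxybenzaldehyde (C–D allyl ether)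
Conditions: K2CO3, DMSO, 120 °C
Reagents that add atoms: none
Why: The same para-formyl-activated SNAr as in step 7, here with an unhindered phenoxide whose own fluorine lacks any acceptor and whose base-stable acetals survive, so only the fluoride of 3 can be displaced.

**Step 10**
Reactants: 14 C–D allyl ether
Product: 15 4-[4-fluoro-3,5-bis(1,3-dioxolan-2-yl)phenoxy]-3-hydroxy-5-methoxybenzaldehyde (C–D phenol)
Conditions: Pd(PPh3)4 (5 mol %), morpholine, THF, rt; aq NH4Cl wash
Reagents that add atoms: none
Why: Tsuji–Trost-type deallylation under essentially neutral conditions, orthogonal to the two dioxolanes, and run while no doubly activated aryl ether is present that morpholine could attack.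

**Step 11**
Reactants: 15 C–D phenol; 8 2-fluoro-5-methoxybenzene-1,3-dicarbaldehyde
Product: 17 2-[2-(4-fluoro-3,5-diformylphenoxy)-5-formyl-3-methoxyphenoxy]-5-methoxybenzene-1,3-dicarbaldehyde (C–D–E fluoro pentaaldehyde), via bis-dioxolane trimer 16 (not isolated)
Conditions: K2CO3, 4 Å MS, DMF, 0 °C → rt; filter; THF, 2 M aq HCl, rt
Reagents that add atoms: water, O
Why: SNAr at a C–F carbon flanked by two ortho formyl groups should run at room temperature, where the singly activated ether carbon D C-1 and the unactivated fluorine of ring C are inert and exchange at E C-1 is degenerate; dilute acid then hydrolyses the silica-sensitive dioxolanes without isolation.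

**Step 12**
Reactants: 13 A–B phenol; 17 C–D–E fluoro pentaaldehyde
Product: 18 pentamer hexa-aldehyde: A 3,5-dimethoxyphenoxy; B 2-OMe, 4-CHO; C 2,6-(CHO)2; D 2-OMe, 4-CHO; E 2,6-(CHO)2, 4-OMe
Conditions: K2CO3, 4 Å MS, DMF, 0 °C → rt; 13 added slowly to 17 (1.1 equiv)
Reagents that add atoms: none
Why: SNAr at C C-1 between two ortho formyl groups: addition is rate-limiting and is accelerated by fluorine, so fluoride should be displaced far faster than aryloxide from the equally activated but much more crowded ether carbon E C-1, and slow addition to a slight excess of 17 keeps free phenoxide scarce.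

**Step 13**
Reactants: 18 pentamer hexa-aldehyde
Product: 20 pentamethyl pentamer hexaphenol (OH at B C-4, C C-2, C C-6, D C-4, E C-2, E C-6), via hexaformate 19 (not isolated)
Conditions: mCPBA (dried, 10 equiv), Na2HPO4, CH2Cl2, 0 → 40 °C; Me2S, 0 °C; filter, evaporate; HCl (cat.), degassed MeOH, rt, Ar
Reagents that add atoms: meta-chloroperbenzoic acid, OOC(=O)c1cccc(Cl)c1
Why: The peracid adds to each formyl carbon to give a Criegee adduct, from which the aryl group shifts to the peroxide oxygen as 3-chlorobenzoate leaves, so that each C–CHO becomes C–O–CHO and the six new aryl C–O bonds (B C-4, C C-2, C C-6, D C-4, E C-2, E C-6) are made. The closest known reaction type is the Baeyer–Villiger (Dakin-type) oxidation of alkoxy- and aryloxybenzaldehydes to aryl formates, including 2,3-dialkoxy and 3,4,5-trialkoxy cases in which the donor oxygen is flanked and twisted as it is here. No ring closes and no stereocentre arises. The selectivity needed is aryl over hydride migration at all six sites, and the substrate secures it because every migrating carbon has an ether oxygen ortho (C-1 of rings C and E) or para (C-1 of rings B and D) that stabilises the positive charge building up in the shift. Protection against over-oxidation rests on the products staying as electron-poor formates until Me2S has destroyed the peracid, on the phosphate buffer that keeps acid and traces of water from cleaving them early, and on the choice of mCPBA rather than a stronger peracid so that ring A is left alone. Acid-catalysed transesterification in degassed methanol then releases the six phenols with loss of methyl formate.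

**Step 14**
Reactants: 20 pentamethyl pentamer hexaphenol
Product: 21 CNP0018313.0 (target pentamer, eleven free hydroxyls)
Conditions: BBr3 (15 equiv), CH2Cl2, −78 °C → rt; ice-water, Ar
Reagents that add atoms: none
Why: Exhaustive BBr3 cleavage of the five aryl methyl ethers, a reaction that does not touch diaryl ether bonds; the excess reagent allows for the six phenols that bind boron first.

**Compound list**
1 | 4-fluoro-3,5-dimethoxybenzaldehyde | COc1cc(C=O)cc(OC)c1F | starting material
2 | 4-fluoro-3-hydroxy-5-methoxybenzaldehyde | COc1cc(C=O)cc(O)c1F | intermediate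
3 | 3-(allyloxy)-4-fluoro-5-methoxybenzaldehyde | C=CCOc1cc(C=O)cc(OC)c1F | intermediate
4 | 2-fluoro-5-methoxybenzaldehyde | COc1ccc(F)c(C=O)c1 | starting material
5 | 2-(2-fluoro-5-methoxyphenyl)-1,3-dioxolane | COc1ccc(F)c(C2OCCO2)c1 | intermediate
6 | [3-(1,3-dioxolan-2-yl)-2-fluoro-5-methoxyphenyl]lithium | COc1cc([Li])c(F)c(C2OCCO2)c1 | intermediate
7 | 3-(1,3-dioxolan-2-yl)-2-fluoro-5-methoxybenzaldehyde | COc1cc(C=O)c(F)c(C2OCCO2)c1 | intermediate
8 | 2-fluoro-5-methoxybenzene-1,3-dicarbaldehyde | COc1cc(C=O)c(F)c(C=O)c1 | intermediate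
9 | 2-fluoro-5-hydroxybenzene-1,3-dicarbaldehyde | Oc1cc(C=O)c(F)c(C=O)c1 | intermediate
10 | 4-fluoro-3,5-bis(1,3-dioxolan-2-yl)phenol | Oc1cc(C2OCCO2)c(F)c(C2OCCO2)c1 | intermediate
11 | 3,5-dimethoxyphenol | COc1cc(O)cc(OC)c1 | starting material
12 | 3-(allyloxy)-4-(3,5-dimethoxyphenoxy)-5-methoxybenzaldehyde | COc1cc(OC)cc(Oc2c(OC)cc(C=O)cc2OCC=C)c1 | intermediate
13 | 4-(3,5-dimethoxyphenoxy)-3-hydroxy-5-methoxybenzaldehyde | COc1cc(OC)cc(Oc2c(OC)cc(C=O)cc2O)c1 | intermediate
14 | 3-(allyloxy)-4-[4-fluoro-3,5-bis(1,3-dioxolan-2-yl)phenoxy]-5-methoxybenzaldehyde | C=CCOc1cc(C=O)cc(OC)c1Oc1cc(C2OCCO2)c(F)c(C2OCCO2)c1 | intermediate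
15 | 4-[4-fluoro-3,5-bis(1,3-dioxolan-2-yl)phenoxy]-3-hydroxy-5-methoxybenzaldehyde | Oc1cc(C=O)cc(OC)c1Oc1cc(C2OCCO2)c(F)c(C2OCCO2)c1 | intermediate
16 | 2-{2-[4-fluoro-3,5-bis(1,3-dioxolan-2-yl)phenoxy]-5-formyl-3-methoxyphenoxy}-5-methoxybenzene-1,3-dicarbaldehyde | COc1cc(C=O)c(Oc2cc(C=O)cc(OC)c2Oc2cc(C3OCCO3)c(F)c(C3OCCO3)c2)c(C=O)c1 | intermediate
17 | 2-[2-(4-fluoro-3,5-diformylphenoxy)-5-formyl-3-methoxyphenoxy]-5-methoxybenzene-1,3-dicarbaldehyde | COc1cc(C=O)c(Oc2cc(C=O)cc(OC)c2Oc2cc(C=O)c(F)c(C=O)c2)c(C=O)c1 | intermediate
18 | pentamer hexa-aldehyde (CHO at B C-4, C C-2, C C-6, D C-4, E C-2, E C-6; five OMe) | COc1cc(OC)cc(Oc2c(OC)cc(C=O)cc2Oc2c(C=O)cc(Oc3c(OC)cc(C=O)cc3Oc3c(C=O)cc(OC)cc3C=O)cc2C=O)c1 | intermediate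
19 | pentamer hexaformate (OCHO at the same six positions) | COc1cc(OC)cc(Oc2c(OC)cc(OC=O)cc2Oc2c(OC=O)cc(Oc3c(OC)cc(OC=O)cc3Oc3c(OC=O)cc(OC)cc3OC=O)cc2OC=O)c1 | intermediate
20 | pentamethyl pentamer hexaphenol | COc1cc(OC)cc(Oc2c(OC)cc(O)cc2Oc2c(O)cc(Oc3c(OC)cc(O)cc3Oc3c(O)cc(OC)cc3O)cc2O)c1 | intermediate
21 | CNP0018313.0 | Oc1cc(O)cc(Oc2c(O)cc(O)cc2Oc2c(O)cc(Oc3c(O)cc(O)cc3Oc3c(O)cc(O)cc3O)cc2O)c1 | target

**Step count**
- Total steps: 14.
- Longest linear sequence: 10 (steps 3, 4, 5, 6, 9, 10, 11, 12, 13, 14).

**Steps most likely to fail**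

1. **Step 13.**
   - Risk: hydride may migrate instead of aryl at the four formyl groups of rings C and E, where the only donor is a twisted ortho aryloxy oxygen. The sixfold oxidation may also stall part-way, or ring A may be hydroxylated on long exposure.
   - Fallback: the migrating hydrogen is removed altogether.
   - From 18, MeMgBr (THF, −78 °C) would give the hexakis(1-hydroxyethyl) pentamer F1 as a diastereomer mixture of no consequence.
   - Dess–Martin periodinane would then give the hexaacetyl pentamer F2.
   - Baeyer–Villiger oxidation of these aryl methyl ketones (mCPBA, cat. CF3CO2H, CH2Cl2), in which methyl is the poorest migrating group, would give the pentamer hexaacetate F3.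
   - Methanolysis (cat. HCl, degassed MeOH) comes back to the route at 20.

2. **Step 12.**
   - Risk: aryloxy exchange, in which the A–B phenoxide adds at E C-1 and expels the D phenoxide, which then oligomerises through the ring C fluoride.
   - Fallback: the order of assembly changes from 2+3 to 2+2+1.
   - From 14, aqueous HCl in THF would give 3-(allyloxy)-4-(4-fluoro-3,5-diformylphenoxy)-5-methoxybenzaldehyde F4.
   - Coupling of F4 with 13 (K2CO3, DMF, rt) takes place with no other doubly activated ether present, so that exchange can only be degenerate. It would give the A–B–C–D allyl ether tetraaldehyde F5.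
   - Deallylation with a non-basic trap (Pd(PPh3)4, TolSO2Na, THF/MeOH) would give the A–B–C–D phenol F6.
   - F6 is then treated with a threefold excess of the cheap monomeric fluoride 8, which outcompetes the one exchangeable ether carbon and comes back to the route at 18.

3. **Step 9.**
   - Risk: addition to a C–F carbon crowded and electronically damped by two flanking alkoxy groups may be sluggish. That would force temperatures at which the allyl ether rearranges or the aldehyde degrades.
   - Fallback: the bond is made by metal catalysis instead of addition–elimination.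
   - Purchasable 4-bromo-3,5-dimethoxybenzaldehyde is taken through the operations of steps 1 and 2. This would give 4-bromo-3-hydroxy-5-methoxybenzaldehyde F7 and then 3-(allyloxy)-4-bromo-5-methoxybenzaldehyde F8.
   - From 10, an Ullmann-type coupling with F8 (CuI, picolinic acid, K3PO4, DMSO, 90 °C) comes back to the route at 14.

**Further compounds**
F1 | step 13 | hexakis(1-hydroxyethyl) pentamer (diastereomer mixture) | COc1cc(OC)cc(Oc2c(OC)cc(C(C)O)cc2Oc2c(C(C)O)cc(Oc3c(OC)cc(C(C)O)cc3Oc3c(C(C)O)cc(OC)cc3C(C)O)cc2C(C)O)c1
F2 | step 13 | hexaacetyl pentamer | COc1cc(OC)cc(Oc2c(OC)cc(C(C)=O)cc2Oc2c(C(C)=O)cc(Oc3c(OC)cc(C(C)=O)cc3Oc3c(C(C)=O)cc(OC)cc3C(C)=O)cc2C(C)=O)c1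
F3 | step 13 | pentamer hexaacetate | COc1cc(OC)cc(Oc2c(OC)cc(OC(C)=O)cc2Oc2c(OC(C)=O)cc(Oc3c(OC)cc(OC(C)=O)cc3Oc3c(OC(C)=O)cc(OC)cc3OC(C)=O)cc2OC(C)=O)c1
F4 | step 12 | 3-(allyloxy)-4-(4-fluoro-3,5-diformylphenoxy)-5-methoxybenzaldehyde | C=CCOc1cc(C=O)cc(OC)c1Oc1cc(C=O)c(F)c(C=O)c1
F5 | step 12 | A–B–C–D allyl ether tetraaldehyde | COc1cc(OC)cc(Oc2c(OC)cc(C=O)cc2Oc2c(C=O)cc(Oc3c(OC)cc(C=O)cc3OCC=C)cc2C=O)c1
F6 | step 12 | A–B–C–D phenol tetraaldehyde | COc1cc(OC)cc(Oc2c(OC)cc(C=O)cc2Oc2c(C=O)cc(Oc3c(OC)cc(C=O)cc3O)cc2C=O)c1
F7 | step 9 | 4-bromo-3-hydroxy-5-methoxybenzaldehyde | COc1cc(C=O)cc(O)c1Br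
F8 | step 9 | 3-(allyloxy)-4-bromo-5-methoxybenzaldehyde | C=CCOc1cc(C=O)cc(OC)c1Br
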